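**Assumption:** Gemichalcone A has no stereocentres, so "single enantiomer" is read as the single geometric isomer drawn: chalcone C=C (E), feruloyl C=C (E), side-chain trisubstituted C=C (Z, with CH2O cis to ArCH2).

## Retrosynthetic overview

1. Ester C–O bond (Steglich): MOM-protected ferulic acid (catechol, then Heck with acrylic acid) plus the chalcone (Z)-allylic alcohol.
2. Chalcone C=C (Claisen–Schmidt): C3-substituted resacetophenone plus 4-(MOMO)benzaldehyde (from 4-bromophenol).
3. Key ArCH2–CH= bond: Rh-catalysed deaminative benzyl–alkenyl coupling of a phenolic Mannich ammonium salt (via an o-quinone methide) with a (Z)-alkenyl boronate.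
4. Z geometry is fixed before the coupling by Cu-catalysed anti-carbomagnesiation/iodination of propargyl alcohol; both E alkenes arise from Heck and aldol condensation.
5. No ring is constructed; the three benzene rings come intact from resorcinol, 4-bromophenol and catechol.

## Route

**Step 1**
Reactants: 1 resorcinol; 2 acetic acid
Product: 3, 2,4-dihydroxyacetophenone
Conditions: ZnCl2, AcOH (neat), 140 °C
Reagents that add atoms: none
Why: Nencki (Friedel–Crafts) C-acylation of resorcinol goes para to one OH and ortho to the other, giving the chelated ketone.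

**Step 2**
Reactants: 3; 4 formaldehyde
Product: 5, 1-{3-[(dimethylamino)methyl]-2,4-dihydroxyphenyl}ethan-1-one
Conditions: 37% aq. HCHO (1.0 equiv), 40% aq. Me2NH (1.05 equiv), EtOH, 0 °C → rt
Reagents that add atoms: dimethylamine, CNC
Why: Phenolic Mannich reaction; by analogy with C8 aminomethylation of 7-hydroxychromones, the chelated 4-acylresorcinol should react at C3 between the two oxygens, and one equivalent at low temperature limits bis-aminomethylation.

**Step 3**
Reactants: 5
Product: 6, 1-(3-acetyl-2,6-dihydroxyphenyl)-N,N,N-trimethylmethanaminium triflate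
Conditions: MeOTf (1.0 equiv), CH2Cl2, −20 → 0 °C; precipitate with Et2O
Reagents that add atoms: methyl triflate, COS(=O)(=O)C(F)(F)F
Why: Menshutkin N-methylation of the tertiary benzylic amine is much faster than O-methylation of the un-ionised, hydrogen-bonded phenols, and gives an o-quinone methide precursor with a non-coordinating counter-ion.

**Step 4**
Reactants: 7 propargyl alcohol; 8 methylmagnesium bromide
Product: 9, (Z)-3-iodo-2-methylprop-2-en-1-ol
Conditions: MeMgBr (2.5 equiv), CuI (10 mol%), THF, −10 °C → rt; then I2, −40 → 0 °C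
Reagents that add atoms: iodine, II
Why: Alkoxide-directed Cu-catalysed anti-carbomagnesiation puts Me on C2 and Mg on C3 in a five-membered chelate cis to CH2O, and iodinolysis with retention gives only the Z-vinyl iodide.

**Step 5**
Reactants: 9
Product: 10, (Z)-tert-butyl[(3-iodo-2-methylprop-2-en-1-yl)oxy]dimethylsilane
Conditions: TBSCl, imidazole, CH2Cl2, 0 °C → rt
Reagents that add atoms: TBSCl, CC(C)(C)[Si](C)(C)Cl
Why: Standard silylation of a primary alcohol; the alkene is untouched.

**Step 6**
Reactants: 10
Product: 11, (Z)-tert-butyldimethyl{[2-methyl-3-(4,4,5,5-tetramethyl-1,3,2-dioxaborolan-2-yl)prop-2-en-1-yl]oxy}silane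
Conditions: t-BuLi (2.1 equiv), Et2O, −78 °C; then i-PrOBpin, −78 °C → rt
Reagents that add atoms: 2-isopropoxy-4,4,5,5-tetramethyl-1,3,2-dioxaborolane, CC(C)OB1OC(C)(C)C(C)(C)O1
Why: I/Li exchange and borylation of the configurationally stable vinyllithium proceed with retention; holding −78 °C until the borate quench suppresses 1,4 O→C silyl migration.

**Step 7 (key step)**
Reactants: 6; 11
Product: 12, 1-{3-[(2Z)-4-{[tert-butyl(dimethyl)silyl]oxy}-3-methylbut-2-en-1-yl]-2,4-dihydroxyphenyl}ethan-1-one
Conditions: [Rh(cod)OH]2 (2.5 mol%), 11 (1.5 equiv), K3PO4 (2.5 equiv), 1,4-dioxane/H2O 10:1, 50 °C, 6 added over 2 h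
Reagents that add atoms: none
Why: Proposed new method: a Rh(I)-catalysed deaminative benzyl–alkenyl (sp3–sp2) Suzuki-type coupling in which mild base turns the o-hydroxybenzyl ammonium salt into a transient o-quinone methide (loss of NMe3), the (Z)-alkenyl–Rh(I) from B→Rh transmetalation adds 1,4 to the exocyclic CH2 (driven by rearomatisation), and the Rh phenoxide is hydrolysed back to Rh–OH, so the ArCH2–CH= bond forms with retention of the Z geometry; phosphine-free Rh/diene is used because phosphines trap o-quinone methides, triflate because halide slows transmetalation, and slow addition keeps the methide concentration low; the closest known reaction types are Hayashi–Miyaura 1,4-addition of alkenylboron reagents to enones, boronate additions to o-quinone methides and Suzuki couplings of benzylic ammonium salts.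

**Step 8**
Reactants: 12
Product: 13, 1-{3-[(2Z)-4-{[tert-butyl(dimethyl)silyl]oxy}-3-methylbut-2-en-1-yl]-2-hydroxy-4-(methoxymethoxy)phenyl}ethan-1-one
Conditions: MOMCl (1.2 equiv), K2CO3, acetone, rt
Reagents that add atoms: chloromethyl methyl ether, COCCl
Why: Williamson-type alkylation is selective for the 4-OH because the 2-OH is locked in a hydrogen bond to the ketone.

**Step 9**
Reactants: 14, 4-bromophenol
Product: 15, 1-bromo-4-(methoxymethoxy)benzene
Conditions: MOMCl, i-Pr2NEt, CH2Cl2, 0 °C → rt
Reagents that add atoms: chloromethyl methyl ether, COCCl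
Why: Routine phenol protection as the MOM acetal.

**Step 10**
Reactants: 15
Product: 16, 4-(methoxymethoxy)benzaldehyde
Conditions: n-BuLi, THF, −78 °C; then DMF, −78 °C → rt
Reagents that add atoms: N,N-dimethylformamide, CN(C)C=O
Why: Br/Li exchange is faster than ortho-lithiation at −78 °C, and the aryllithium is formylated by DMF (Bouveault).

**Step 11**
Reactants: 13; 16
Product: 17, (2E)-1-{3-[(2Z)-4-{[tert-butyl(dimethyl)silyl]oxy}-3-methylbut-2-en-1-yl]-2-hydroxy-4-(methoxymethoxy)phenyl}-3-[4-(methoxymethoxy)phenyl]prop-2-en-1-one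
Conditions: KOH (50% aq.), EtOH, rt, 36 h
Reagents that add atoms: none
Why: Claisen–Schmidt aldol condensation with E1cB dehydration gives the E-enone, as established for 3-prenyl-2-hydroxy-4-MOMO-acetophenones; MOM ethers, the Z-alkene and the alkyl TBS ether tolerate the base, and any desilylated material converges in step 12.

**Step 12**
Reactants: 17
Product: 18, (2E)-1-{2-hydroxy-3-[(2Z)-4-hydroxy-3-methylbut-2-en-1-yl]-4-(methoxymethoxy)phenyl}-3-[4-(methoxymethoxy)phenyl]prop-2-en-1-one
Conditions: TBAF/AcOH (1:1), THF, 0 °C → rt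
Reagents that add atoms: none
Why: Fluoride desilylation; the acetic acid buffer keeps the 2'-phenol protonated so the chalcone does not cyclise to the flavanone.

**Step 13**
Reactants: 19, catechol
Product: 20, 2-methoxyphenol (guaiacol)
Conditions: MeI (1.0 equiv), K2CO3 (1.0 equiv), acetone, reflux
Reagents that add atoms: iodomethane, CI
Why: Statistical Williamson mono-methylation; guaiacol is separated from veratrole and catechol by base extraction or distillation.

**Step 14**
Reactants: 20
Product: 21, 4-bromo-2-methoxyphenol
Conditions: NBS, MeCN, 0 °C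
Reagents that add atoms: N-bromosuccinimide, O=C1CCC(=O)N1Br
Why: Electrophilic bromination is directed para to the free OH, the stronger donor.

**Step 15**
Reactants: 21
Product: 22, 4-bromo-2-methoxy-1-(methoxymethoxy)benzene
Conditions: MOMCl, i-Pr2NEt, CH2Cl2, 0 °C → rt
Reagents that add atoms: chloromethyl methyl ether, COCCl
Why: Routine phenol protection, needed so the acid cannot self-acylate in step 17.

**Step 16**
Reactants: 22; 23 acrylic acid
Product: 24, (2E)-3-[3-methoxy-4-(methoxymethoxy)phenyl]prop-2-enoic acid
Conditions: Pd(OAc)2 (2 mol%), P(o-tol)3 (4 mol%), Et3N, DMF, 100 °C; citric acid work-up (pH 4)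
Reagents that add atoms: none
Why: Mizoroki–Heck arylation of acrylic acid; syn-insertion and syn-β-hydride elimination give the E-cinnamic acid, and the MOM ether survives the basic medium and mild work-up.

**Step 17**
Reactants: 18; 24
Product: 25, (2Z)-4-{2-hydroxy-6-(methoxymethoxy)-3-[(2E)-3-[4-(methoxymethoxy)phenyl]prop-2-enoyl]phenyl}-2-methylbut-2-en-1-yl (2E)-3-[3-methoxy-4-(methoxymethoxy)phenyl]prop-2-enoate
Conditions: 24 (1.1 equiv), EDC·HCl, DMAP (0.2 equiv), CH2Cl2, 0 °C → rt
Reagents that add atoms: none
Why: Steglich esterification acylates the primary allylic alcohol far faster than the chelated 2'-phenol, and no step touches the alkene geometries.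

**Step 18**
Reactants: 25
Product: 26, Gemichalcone A
Conditions: TMSOTf, 2,2'-bipyridyl, MeCN, 0 °C → rt; then H2O
Reagents that add atoms: none
Why: Aprotic, buffered Lewis-acid cleavage of the three aryl MOM acetals (via aryl silyl ethers hydrolysed on work-up) avoids the alcoholic acid or base that would transesterify the allylic ferulate or cyclise the 2'-hydroxychalcone.

## Compound list

1 | resorcinol | Oc1cccc(O)c1 | starting material
2 | acetic acid | CC(=O)O | starting material
3 | 2,4-dihydroxyacetophenone | CC(=O)c1ccc(O)cc1O | intermediate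
4 | formaldehyde | C=O | starting material
5 | 1-{3-[(dimethylamino)methyl]-2,4-dihydroxyphenyl}ethan-1-one | CC(=O)c1ccc(O)c(CN(C)C)c1O | intermediate
6 | 1-(3-acetyl-2,6-dihydroxyphenyl)-N,N,N-trimethylmethanaminium triflate | CC(=O)c1ccc(O)c(C[N+](C)(C)C)c1O.[O-]S(=O)(=O)C(F)(F)F | intermediate
7 | propargyl alcohol | C#CCO | starting material
8 | methylmagnesium bromide | C[Mg]Br | starting material
9 | (Z)-3-iodo-2-methylprop-2-en-1-ol | OC/C(C)=C\I | intermediate
10 | (Z)-tert-butyl[(3-iodo-2-methylprop-2-en-1-yl)oxy]dimethylsilane | CC(C)(C)[Si](C)(C)OC/C(C)=C\I | intermediate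
11 | (Z)-TBSOCH2–C(CH3)=CH–Bpin | CC(C)(C)[Si](C)(C)OC/C(C)=C\B1OC(C)(C)C(C)(C)O1 | intermediate
12 | 1-{3-[(2Z)-4-(TBSO)-3-methylbut-2-en-1-yl]-2,4-dihydroxyphenyl}ethan-1-one | CC(=O)c1ccc(O)c(C/C=C(C)\CO[Si](C)(C)C(C)(C)C)c1O | intermediate
13 | 1-{3-[(2Z)-4-(TBSO)-3-methylbut-2-en-1-yl]-2-hydroxy-4-(methoxymethoxy)phenyl}ethan-1-one | CC(=O)c1ccc(OCOC)c(C/C=C(C)\CO[Si](C)(C)C(C)(C)C)c1O | intermediate
14 | 4-bromophenol | Oc1ccc(Br)cc1 | starting material
15 | 1-bromo-4-(methoxymethoxy)benzene | COCOc1ccc(Br)cc1 | intermediate
16 | 4-(methoxymethoxy)benzaldehyde | COCOc1ccc(C=O)cc1 | intermediate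
17 | TBS-protected bis-MOM chalcone (2E, side chain 2Z) | COCOc1ccc(/C=C/C(=O)c2ccc(OCOC)c(C/C=C(C)\CO[Si](C)(C)C(C)(C)C)c2O)cc1 | intermediate
18 | bis-MOM chalcone (Z)-allylic alcohol | COCOc1ccc(/C=C/C(=O)c2ccc(OCOC)c(C/C=C(C)\CO)c2O)cc1 | intermediate
19 | catechol | Oc1ccccc1O | starting material
20 | 2-methoxyphenol | COc1ccccc1O | intermediate
21 | 4-bromo-2-methoxyphenol | COc1cc(Br)ccc1O | intermediate
22 | 4-bromo-2-methoxy-1-(methoxymethoxy)benzene | COCOc1ccc(Br)cc1OC | intermediate
23 | acrylic acid | C=CC(=O)O | starting material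
24 | (2E)-3-[3-methoxy-4-(methoxymethoxy)phenyl]prop-2-enoic acid | COCOc1ccc(/C=C/C(=O)O)cc1OC | intermediate
25 | tris-MOM Gemichalcone A | COCOc1ccc(/C=C/C(=O)OC/C(C)=C\Cc2c(OCOC)ccc(C(=O)/C=C/c3ccc(OCOC)cc3)c2O)cc1OC | intermediate
26 | Gemichalcone A | COc1cc(/C=C/C(=O)OC/C(C)=C\Cc2c(O)ccc(C(=O)/C=C/c3ccc(O)cc3)c2O)ccc1O | target

## Step count and risks

**Total steps:** 18

**Longest linear sequence:** 9 (steps 1, 2, 3, 7, 8, 11, 12, 17, 18; the branch 4, 5, 6, 7, 8, 11, 12, 17, 18 is equally long)

**Steps most likely to fail**

1. **Step 7 (proposed new coupling).** Risks are o-quinone methide hydration or oligomerisation, slow B→Rh transfer and protodeboronation. Fallback with known chemistry and reversed polarity: Duff formylation of 3 at C3, bis-MOM protection, aldehyde-selective NaBH4 reduction, MsCl/LiCl to the benzylic chloride, Zn/LiCl insertion to a ketone-tolerant benzylic zinc, then standard Pd(OAc)2/SPhos Negishi coupling with vinyl iodide 10 (retention at the alkenyl carbon). The product is the 2,4-bis-MOM analogue of 13 and enters at step 11.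

2. **Step 18 (global MOM removal).** Risks are ionisation of the allylic ferulate with phenol cyclisation, flavanone formation and ester cleavage. Fallback is a silyl endgame: strip MOM and TBS from 17 with HCl/MeOH before any ester is present, persilylate with TBSCl/imidazole, unmask only the primary allylic OTBS (PPTS, MeOH), esterify with TBS-protected ferulic acid, and finish with buffered HF·pyridine, which is neutral towards the ester and chalcone.

3. **Step 2 (Mannich regiochemistry).** The risk is C5 or bis-aminomethylation. Fallback installs the C3 handle as a halogen: I2/HIO3 iodination of 3 at C3, bis-MOM protection, conversion to the arylboronate, and Pd-catalysed aryl–allyl Suzuki coupling with the (Z)-allylic carbonate made from 10 (t-BuLi, then (CH2O)n, then ClCO2Me). This forms the Ar–CH2 bond instead and needs no o-quinone methide.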